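The route rests on cutting the C2–C3 bond of the dihydrofuran ring B (O1, C2, C3, C3a, C7a). The C3 carbinol and its neighbour C2, which carries O1 and an exocyclic 1,1-disubstituted alkene, together are a homoallylic alcohol, the signature of an allylboron addition to an aldehyde. An aryl (E)-enol ether whose allylic carbon bears a pinacol boronate, with a formyl group ortho to the ether oxygen, is therefore closed by a chiral phosphoric acid; one operation forms C2–C3, ring B, both ring stereocentres (trans) and the isopropenyl group. Acetylation, ketone reduction, tigloylation and allylic oxidation finish the target.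

Key step: step 9

Remarks on the chemistry (one line each)
- Reading of the target: ring B is trans with (2S,3R), the side-chain carbinol is (R), and the ester is the (E)-configured tiglate.
- Assumption: the uncatalysed ring closure of 14 is slow below about −40 °C, so 14 is made at −78 °C, passed cold to the catalyst and never stored.
- Boron is introduced through an allylpalladium intermediate, which delivers it to the unsubstituted allyl terminus; a borylcopper reagent would substitute in the SN2′ sense and put boron on the oxygen-bearing carbon.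
- The enol ether is made from a β-bromo enal, because exchanging the alkoxy group of a vinylogous ester for an acidic, weakly nucleophilic phenol is uphill.
- The free benzylic hydroxyl sits next to the enol ether only in 8 and 12; both are kept neutral or basic so that it does not add across the enol ether.

Step 1
Reactants: 1 4-hydroxyacetophenone
Product: 3 5-acetyl-2-hydroxybenzaldehyde, via ortho-hydroxymethylphenol 2 (not isolated)
Conditions: MgCl2 (1.5 equiv), Et3N (3.8 equiv), (CH2O)n (6 equiv), MeCN, reflux; then 1 M HCl
Reagents that add atoms: formaldehyde (as paraformaldehyde), C=O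
Why: Casnati–Skattebøl ortho-formylation: the magnesium phenoxide directs formaldehyde to the only free ortho position (para is blocked by the acetyl group) and a second formaldehyde oxidises the resulting benzylic alkoxide by hydride transfer, so no separate oxidant is needed.

Step 2
Reactants: 4 methacrolein
Product: 6 (2E)-3-bromo-2-methylprop-2-enal, via 2,3-dibromo-2-methylpropanal 5 (not isolated)
Conditions: Br2 (1.0 equiv), CH2Cl2, −78 → 0 °C; then Et3N (1.2 equiv), 0 °C → rt
Reagents that add atoms: bromine, BrBr
Why: Bromine adds across the alkene and triethylamine then removes HBr by E2 elimination (tertiary α-bromide, β-hydrogen on the bromomethyl carbon), giving the conjugated β-bromo enal, whose (E) isomer with bromine trans to the formyl group is the more stable one.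

Step 3
Reactants: 3 5-acetyl-2-hydroxybenzaldehyde; 6 (2E)-3-bromo-2-methylprop-2-enal
Product: 7 (2E)-3-(4-acetyl-2-formylphenoxy)-2-methylprop-2-enal
Conditions: K2CO3 (1.2 equiv), DMF, 0 °C → rt
Reagents that add atoms: (2E)-3-bromo-2-methylprop-2-enal (6), Br/C=C(\C)C=O
Why: Nucleophilic vinylic substitution by addition–elimination: the phenoxide adds to the β-carbon of the enal and the enolate expels bromide at once, and the push–pull product settles as the (E) isomer with the aryloxy group trans to the formyl group, which is the geometry the allylboronate must have.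

Step 4
Reactants: 7 (2E)-3-(4-acetyl-2-formylphenoxy)-2-methylprop-2-enal
Product: 8 1-[3-(hydroxymethyl)-4-{[(1E)-3-hydroxy-2-methylprop-1-en-1-yl]oxy}phenyl]ethanone
Conditions: NaBH4 (0.7 equiv), EtOH/CH2Cl2 (3:7), −78 °C; pH 7 phosphate buffer
Reagents that add atoms: none
Why: Chemoselective 1,2-reduction: at −78 °C borohydride reduces the aryl aldehyde and the vinylogous formyl group far faster than the aryl methyl ketone, hydride delivery to the carbonyl carbon leaves the enol ether geometry untouched, and the neutral work-up keeps the benzylic hydroxyl from adding to the enol ether.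

Step 5
Reactants: 8 1-[3-(hydroxymethyl)-4-{[(1E)-3-hydroxy-2-methylprop-1-en-1-yl]oxy}phenyl]ethanone
Product: 9 (2E)-3-[4-acetyl-2-(acetoxymethyl)phenoxy]-2-methylprop-2-en-1-yl acetate
Conditions: Ac2O (2.5 equiv), pyridine, DMAP (cat.), CH2Cl2, 0 °C
Reagents that add atoms: acetic anhydride, CC(=O)OC(C)=O
Why: Standard O-acylation, which turns the allylic hydroxyl into the leaving group for palladium and masks the benzylic hydroxyl, which if free could add to the neighbouring enol ether or capture the allylpalladium intermediate.

Step 6
Reactants: 9 (2E)-3-[4-acetyl-2-(acetoxymethyl)phenoxy]-2-methylprop-2-en-1-yl acetate; 10 bis(pinacolato)diboron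
Product: 11 [5-acetyl-2-({(1E)-2-methyl-3-(4,4,5,5-tetramethyl-1,3,2-dioxaborolan-2-yl)prop-1-en-1-yl}oxy)phenyl]methyl acetate
Conditions: Pd2(dba)3 (2.5 mol%), DMSO, 50 °C
Reagents that add atoms: bis(pinacolato)diboron (10), CC1(C)OB(OC1(C)C)B1OC(C)(C)C(C)(C)O1
Why: Miyaura borylation of an allylic acetate: oxidative addition to zerovalent palladium gives the 1-aryloxy-2-methylallyl complex, acetate-assisted transmetalation with the diboron and reductive elimination at the unsubstituted terminus give the primary allylboronate with the (E) geometry carried over from the syn complex formed first, while the benzylic acetate and the ketone should not react under ligand-free conditions.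

Step 7
Reactants: 11 [5-acetyl-2-({(1E)-2-methyl-3-(4,4,5,5-tetramethyl-1,3,2-dioxaborolan-2-yl)prop-1-en-1-yl}oxy)phenyl]methyl acetate
Product: 12 1-[3-(hydroxymethyl)-4-({(1E)-2-methyl-3-(4,4,5,5-tetramethyl-1,3,2-dioxaborolan-2-yl)prop-1-en-1-yl}oxy)phenyl]ethanone
Conditions: K2CO3 (0.2 equiv), MeOH, 0 °C; pH 7 buffer
Reagents that add atoms: none
Why: Base-catalysed transesterification with methanol removes the benzylic acetate as methyl acetate at 0 °C, conditions under which the pinacol boronate, the aryl enol ether and the ketone are stable.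

Step 8
Reactants: 12 1-[3-(hydroxymethyl)-4-({(1E)-2-methyl-3-(4,4,5,5-tetramethyl-1,3,2-dioxaborolan-2-yl)prop-1-en-1-yl}oxy)phenyl]ethanone
Product: 14 5-acetyl-2-({(1E)-2-methyl-3-(4,4,5,5-tetramethyl-1,3,2-dioxaborolan-2-yl)prop-1-en-1-yl}oxy)benzaldehyde, via alkoxydimethylsulfonium chloride 13 (not isolated)
Conditions: (COCl)2 (1.2 equiv), DMSO (2.4 equiv), CH2Cl2, −78 °C; Et3N (4 equiv), −78 °C; filtration through silica with toluene at −78 °C, solution used at once
Reagents that add atoms: none
Why: Swern oxidation: the benzylic alcohol is converted through its alkoxysulfonium salt into the aldehyde at −78 °C without touching the ketone, the enol ether or the boronate, so that aldehyde and allylboronate first meet at a temperature at which thermal ring closure is slow and the cold solution can go straight into step 9.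

Step 9
Reactants: 14 5-acetyl-2-({(1E)-2-methyl-3-(4,4,5,5-tetramethyl-1,3,2-dioxaborolan-2-yl)prop-1-en-1-yl}oxy)benzaldehyde
Product: 16 1-[(2S,3R)-3-hydroxy-2-(prop-1-en-2-yl)-2,3-dihydro-1-benzofuran-5-yl]ethanone, via pinacol borate ester 15 (not isolated)
Conditions: (S)-TRIP [(S)-3,3′-bis(2,4,6-triisopropylphenyl)-1,1′-binaphthyl-2,2′-diyl hydrogen phosphate] (10 mol%), toluene, −78 → −40 °C; then aq. NaHCO3
Reagents that add atoms: none
Why: Proposed new method: boron binds the formyl oxygen and the oxygen-bearing γ-carbon of the allylboronate adds to the carbonyl carbon through a six-membered chair with allylic transposition, while the phosphoric acid is expected to hold this array by a hydrogen bond to a pinacol oxygen and a contact of its P=O group with the formyl hydrogen. The closest known reactions are the thermal intramolecular allylboration of aldehydes by γ-alkoxyallylboronates and the chiral-phosphoric-acid-catalysed addition of pinacol allylboronates to aryl aldehydes; joining the two on a tethered γ-aryloxy substrate is the untested part. Ring B closes in the 5-exo-trig mode, the new C2–C3 bond ending at the formyl carbon with the carbonyl oxygen outside the ring. C2 is set relative to C3 by the (E) enol ether, which places O1 and the aryl carbon C3a both equatorial in the chair so that the two ring hydrogens end up trans, and C3 is set by the catalyst, the (S)-acid being chosen because the (R)-acid directs such boronates to the Re face of aryl aldehydes whereas (3R) here requires attack on the Si face. The step needs bond formation at the γ-carbon and not at the more electron-rich β-carbon of the enol ether, which the closed boron-bridged transition state secures (an open, acid-induced Prins closure would give a chromene), and it needs the catalysed path to outrun the thermal one, which the low temperature and the twist of the formyl group out of the arene plane that closure demands should help. Mild hydrolysis of the pinacol borate ester 15 then frees the alcohol.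

Step 10
Reactants: 16 1-[(2S,3R)-3-hydroxy-2-(prop-1-en-2-yl)-2,3-dihydro-1-benzofuran-5-yl]ethanone
Product: 17 (2S,3R)-5-acetyl-2-(prop-1-en-2-yl)-2,3-dihydro-1-benzofuran-3-yl acetate
Conditions: Ac2O (1.5 equiv), pyridine, DMAP (cat.), CH2Cl2, 0 °C
Reagents that add atoms: acetic anhydride, CC(=O)OC(C)=O
Why: O-Acylation at the hydroxyl oxygen leaves the C3–O bond and hence the configuration untouched, and the cold, weakly basic medium avoids ionisation at the benzylic C3 and aromatisation to the benzofuran.

Step 11
Reactants: 17 (2S,3R)-5-acetyl-2-(prop-1-en-2-yl)-2,3-dihydro-1-benzofuran-3-yl acetate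
Product: 19 (2S,3R)-5-[(1R)-1-hydroxyethyl]-2-(prop-1-en-2-yl)-2,3-dihydro-1-benzofuran-3-yl acetate, via catechol borate ester 18 (not isolated)
Conditions: (S)-Me-CBS oxazaborolidine [(S)-1-methyl-3,3-diphenyltetrahydro-1H,3H-pyrrolo[1,2-c][1,3,2]oxazaborole] (20 mol%), catecholborane (1.8 equiv), toluene, −78 °C; MeOH, then pH 7 buffer
Reagents that add atoms: none
Why: Corey–Bakshi–Shibata reduction: the ketone binds to the (S)-oxazaborolidine with the aryl group away from the catalyst framework and hydride is delivered to the Si face, giving the (R)-1-arylethanol as with acetophenone, while catecholborane at −78 °C leaves the 1,1-disubstituted alkene and the acetate alone.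

Step 12
Reactants: 19 (2S,3R)-5-[(1R)-1-hydroxyethyl]-2-(prop-1-en-2-yl)-2,3-dihydro-1-benzofuran-3-yl acetate
Product: 20 (1R)-1-[(2S,3R)-3-acetoxy-2-(prop-1-en-2-yl)-2,3-dihydro-1-benzofuran-5-yl]ethyl (2E)-2-methylbut-2-enoate
Conditions: tiglic acid (1.5 equiv), DCC (1.5 equiv), DMAP (cat.), CH2Cl2, 0 °C → rt
Reagents that add atoms: tiglic acid [(2E)-2-methylbut-2-enoic acid], C/C=C(\C)C(=O)O
Why: Steglich esterification: the acid is activated as the O-acylisourea and then as the acylpyridinium ion and the alcohol attacks the acyl carbon, so the carbinol C–O bond and its (R) configuration are kept, and the (E) acid is the stable isomer so its geometry holds.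

Step 13
Reactants: 20 (1R)-1-[(2S,3R)-3-acetoxy-2-(prop-1-en-2-yl)-2,3-dihydro-1-benzofuran-5-yl]ethyl (2E)-2-methylbut-2-enoate
Product: 21 (1R)-1-[(2S,3R)-3-acetoxy-2-(3-hydroxyprop-1-en-2-yl)-2,3-dihydro-1-benzofuran-5-yl]ethyl (2E)-2-methylbut-2-enoate
Conditions: SeO2 (0.5 equiv), tBuOOH (3 equiv), CH2Cl2, rt
Reagents that add atoms: tert-butyl hydroperoxide, CC(C)(C)OO (its oxygen atom is passed on through SeO2, O=[Se]=O)
Why: Riley-type allylic oxidation with catalytic SeO2: an ene reaction at the terminal carbon of the 1,1-disubstituted alkene followed by a [2,3]-sigmatropic shift places the hydroxyl on the methyl carbon, which is preferred to the oxygen-bearing C2 methine, and the ester-conjugated tiglate alkene is far less reactive towards the electrophilic selenium reagent.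

Step 14
Reactants: 21 (1R)-1-[(2S,3R)-3-acetoxy-2-(3-hydroxyprop-1-en-2-yl)-2,3-dihydro-1-benzofuran-5-yl]ethyl (2E)-2-methylbut-2-enoate
Product: 22 (1R)-1-[(2S,3R)-3-acetoxy-2-(3-oxoprop-1-en-2-yl)-2,3-dihydro-1-benzofuran-5-yl]ethyl (2E)-2-methylbut-2-enoate
Conditions: MnO2 (activated, 15 equiv), CH2Cl2, rt
Reagents that add atoms: none
Why: Activated MnO2 oxidises only the allylic alcohol and does so under neutral conditions, which spares both esters and the elimination-prone C3 acetate next to the new enal; no stereocentre is touched.

Compound list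
1 | 4-hydroxyacetophenone | CC(=O)c1ccc(O)cc1 | starting material
2 | 1-[4-hydroxy-3-(hydroxymethyl)phenyl]ethanone (present in the flask as its magnesium phenoxide) | CC(=O)c1ccc(O)c(CO)c1 | intermediate
3 | 5-acetyl-2-hydroxybenzaldehyde | CC(=O)c1ccc(O)c(C=O)c1 | intermediate
4 | methacrolein (2-methylprop-2-enal) | C=C(C)C=O | starting material
5 | 2,3-dibromo-2-methylpropanal (racemic, formed in the flask) | O=CC(C)(Br)CBr | intermediate
6 | (2E)-3-bromo-2-methylprop-2-enal | Br/C=C(\C)C=O | intermediate
7 | (2E)-3-(4-acetyl-2-formylphenoxy)-2-methylprop-2-enal | CC(=O)c1ccc(O/C=C(\C)C=O)c(C=O)c1 | intermediate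
8 | 1-[3-(hydroxymethyl)-4-{[(1E)-3-hydroxy-2-methylprop-1-en-1-yl]oxy}phenyl]ethanone | CC(=O)c1ccc(O/C=C(\C)CO)c(CO)c1 | intermediate
9 | (2E)-3-[4-acetyl-2-(acetoxymethyl)phenoxy]-2-methylprop-2-en-1-yl acetate | CC(=O)c1ccc(O/C=C(\C)COC(C)=O)c(COC(C)=O)c1 | intermediate
10 | bis(pinacolato)diboron | CC1(C)OB(OC1(C)C)B1OC(C)(C)C(C)(C)O1 | starting material
11 | [5-acetyl-2-({(1E)-2-methyl-3-(4,4,5,5-tetramethyl-1,3,2-dioxaborolan-2-yl)prop-1-en-1-yl}oxy)phenyl]methyl acetate | CC(=O)c1ccc(O/C=C(\C)CB2OC(C)(C)C(C)(C)O2)c(COC(C)=O)c1 | intermediate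
12 | 1-[3-(hydroxymethyl)-4-({(1E)-2-methyl-3-(4,4,5,5-tetramethyl-1,3,2-dioxaborolan-2-yl)prop-1-en-1-yl}oxy)phenyl]ethanone | CC(=O)c1ccc(O/C=C(\C)CB2OC(C)(C)C(C)(C)O2)c(CO)c1 | intermediate
13 | {[5-acetyl-2-({(1E)-2-methyl-3-(4,4,5,5-tetramethyl-1,3,2-dioxaborolan-2-yl)prop-1-en-1-yl}oxy)phenyl]methoxy}dimethylsulfonium chloride (formed in the flask) | CC(=O)c1ccc(O/C=C(\C)CB2OC(C)(C)C(C)(C)O2)c(CO[S+](C)C)c1.[Cl-] | intermediate
14 | 5-acetyl-2-({(1E)-2-methyl-3-(4,4,5,5-tetramethyl-1,3,2-dioxaborolan-2-yl)prop-1-en-1-yl}oxy)benzaldehyde (key-step precursor) | CC(=O)c1ccc(O/C=C(\C)CB2OC(C)(C)C(C)(C)O2)c(C=O)c1 | intermediate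
15 | 1-[(2S,3R)-2-(prop-1-en-2-yl)-3-[(4,4,5,5-tetramethyl-1,3,2-dioxaborolan-2-yl)oxy]-2,3-dihydro-1-benzofuran-5-yl]ethanone (formed in the flask) | C=C(C)[C@@H]1Oc2ccc(C(C)=O)cc2[C@H]1OB1OC(C)(C)C(C)(C)O1 | intermediate
16 | 1-[(2S,3R)-3-hydroxy-2-(prop-1-en-2-yl)-2,3-dihydro-1-benzofuran-5-yl]ethanone (key-step product) | C=C(C)[C@@H]1Oc2ccc(C(C)=O)cc2[C@H]1O | intermediate
17 | (2S,3R)-5-acetyl-2-(prop-1-en-2-yl)-2,3-dihydro-1-benzofuran-3-yl acetate | C=C(C)[C@@H]1Oc2ccc(C(C)=O)cc2[C@H]1OC(C)=O | intermediate
18 | (2S,3R)-5-[(1R)-1-(1,3,2-benzodioxaborol-2-yloxy)ethyl]-2-(prop-1-en-2-yl)-2,3-dihydro-1-benzofuran-3-yl acetate (formed in the flask) | C=C(C)[C@@H]1Oc2ccc([C@@H](C)OB3Oc4ccccc4O3)cc2[C@H]1OC(C)=O | intermediate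
19 | (2S,3R)-5-[(1R)-1-hydroxyethyl]-2-(prop-1-en-2-yl)-2,3-dihydro-1-benzofuran-3-yl acetate | C=C(C)[C@@H]1Oc2ccc([C@@H](C)O)cc2[C@H]1OC(C)=O | intermediate
20 | (1R)-1-[(2S,3R)-3-acetoxy-2-(prop-1-en-2-yl)-2,3-dihydro-1-benzofuran-5-yl]ethyl (2E)-2-methylbut-2-enoate | C=C(C)[C@@H]1Oc2ccc([C@@H](C)OC(=O)/C(C)=C/C)cc2[C@H]1OC(C)=O | intermediate
21 | (1R)-1-[(2S,3R)-3-acetoxy-2-(3-hydroxyprop-1-en-2-yl)-2,3-dihydro-1-benzofuran-5-yl]ethyl (2E)-2-methylbut-2-enoate | C=C(CO)[C@@H]1Oc2ccc([C@@H](C)OC(=O)/C(C)=C/C)cc2[C@H]1OC(C)=O | intermediate
22 | (1R)-1-[(2S,3R)-3-acetoxy-2-(3-oxoprop-1-en-2-yl)-2,3-dihydro-1-benzofuran-5-yl]ethyl (2E)-2-methylbut-2-enoate | C=C(C=O)[C@@H]1Oc2ccc([C@@H](C)OC(=O)/C(C)=C/C)cc2[C@H]1OC(C)=O | target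

Total step count: 14. Longest linear sequence: 13 steps (steps 1 and 3 to 14, from 4-hydroxyacetophenone); step 2 is a one-step side branch.

The three steps most likely to fail

Step 9 (Proposed new method). The thermal, uncatalysed closure may keep pace with the acid-bound pathway, or the tether may prevent the two-point binding of the acid, so that the two faces of the formyl group are poorly distinguished. Closure through a boat could also erode the trans selectivity. Should the sense of induction be opposite to the intermolecular precedent, the (R)-acid is used. The fallback uses known chemistry, sets out from 14 and comes back at 16. The cold toluene solution of 14 is warmed to room temperature without catalyst. The known thermal intramolecular allylboration then closes ring B through the same chair to the racemic pinacol borate ester F1, and aqueous work-up gives the racemic trans alcohol F2. Kinetic resolution with Candida antarctica lipase B and vinyl acetate in tert-butyl methyl ether acetylates one enantiomer. By the empirical size rule for lipases, with the aryl-fused side as the large substituent, this is expected to be the (2R,3S) alcohol, which gives the (2R,3S)-acetate F3 and leaves 16 for chromatographic separation. If the enzyme preferred the other enantiomer, its acetate would be 17 itself.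

Step 13. The electrophilic selenium reagent may also attack the γ-methyl group of the tiglate or the C2 methine. During a slow oxidation the C3 acetate may also ionise, with loss of acetic acid to the benzofuran. The fallback sets out from 20 and comes back at 22, bypassing 21. An ene-type chlorination with hypochlorous acid made in the flask (Ca(OCl)2, solid CO2, CH2Cl2/H2O, 0 °C) should convert the isopropenyl group into the allylic chloride F4, the tiglate alkene being too electron-poor to react. A Kornblum–Ganem oxidation with 4-methylmorpholine N-oxide (NaI cat., MeCN, rt) should then turn the chloromethyl group directly into the formyl group of 22.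

Step 6. Reductive elimination may occur at the oxygen-bearing allyl terminus, syn–anti isomerisation of the allylpalladium intermediate may erode the (E) geometry, or the product may couple with a second allyl complex. The fallback sets out from 8 and comes back at 12. It replaces the acetylate–borylate–deacetylate sequence by a protecting-group-free borylation of the allylic hydroxyl itself: Pd(MeCN)4(BF4)2 (5 mol%) and bis(pinacolato)diboron in DMSO/MeOH at room temperature to 40 °C. Under these conditions a boron Lewis acid assists ionisation of the allylic C–OH bond only, so the benzylic alcohol remains and steps 5 and 7 fall away. This fallback makes no compound outside the list.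

Further compounds
F1 | step 9 | racemic trans-1-[2-(prop-1-en-2-yl)-3-[(4,4,5,5-tetramethyl-1,3,2-dioxaborolan-2-yl)oxy]-2,3-dihydro-1-benzofuran-5-yl]ethanone (both enantiomers) | C=C(C)[C@@H]1Oc2ccc(C(C)=O)cc2[C@H]1OB1OC(C)(C)C(C)(C)O1.C=C(C)[C@H]1Oc2ccc(C(C)=O)cc2[C@@H]1OB1OC(C)(C)C(C)(C)O1
F2 | step 9 | racemic trans-1-[3-hydroxy-2-(prop-1-en-2-yl)-2,3-dihydro-1-benzofuran-5-yl]ethanone (both enantiomers) | C=C(C)[C@@H]1Oc2ccc(C(C)=O)cc2[C@H]1O.C=C(C)[C@H]1Oc2ccc(C(C)=O)cc2[C@@H]1O
F3 | step 9 | (2R,3S)-5-acetyl-2-(prop-1-en-2-yl)-2,3-dihydro-1-benzofuran-3-yl acetate | C=C(C)[C@H]1Oc2ccc(C(C)=O)cc2[C@@H]1OC(C)=O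
F4 | step 13 | (1R)-1-[(2S,3R)-3-acetoxy-2-(3-chloroprop-1-en-2-yl)-2,3-dihydro-1-benzofuran-5-yl]ethyl (2E)-2-methylbut-2-enoate | C=C(CCl)[C@@H]1Oc2ccc([C@@H](C)OC(=O)/C(C)=C/C)cc2[C@H]1OC(C)=O
F0 | step 6 | none | none
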